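The vessel holds partner from the start and takes starting material in 4 equal portions, 20 s apart, at constant volume. The new flasks differ in the charge c of starting material, while partner stands at D = 0.600 M.

| setting | noon | midnight | teal | grey | red | amber |
|---|---|---|---|---|---|---|
| starting material | 0.11 M (in portions, 4) | 1 M (in portions, 4) | 0.15 M (in portions, 4) | 0.30 M (in portions, 4) | 0.60 M (in portions, 4) | 1.2 M (in portions, 4) |
| partner | 0.60 M | 0.60 M | 0.600 M | 0.600 M | 0.600 M | 0.600 M |
| remark | run made earlier; portions every 20 s | run made earlier; portions every 20 s | the portions of starting material follow each other after 20 s, the first at the start | the portions of starting material follow each other after 20 s, the first at the start | the portions of starting material follow each other after 20 s, the first at the start | the portions of starting material follow each other after 20 s, the first at the start |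
| time |  |  | 20 min | 20 min | 20 min | 20 min |

- noon (time / min: target / %, starting material / %): 1.00: 3.7, 70.0; 2.00: 10.6, 86.4; 4.00: 23.3, 69.0; 8.00: 38.8, 42.3; 15.0: 50.0, 16.4
- midnight (time / min: target / %, starting material / %): 1.33: 4.7, 91.1; 4.00: 9.8, 60.1; 6.00: 10.3, 41.9; 10.0: 11.0, 20.5; 15.0: 11.1, 8.2

(standard deviation of a reading: 0.3 percentage points)

- [target] at the end for teal, grey, red, amber, in this order
- the course of these numbers from the first flask to the last (hardly changes / rises, then falls / falls all the way / falls, then rises / rises all the way)

A bench rule says: more charge, more target, up to a ceiling. Midnight shows that ceiling. From 6.00 min to 15.0 min target stays between 10.3% and 11.1% while starting material falls from 41.9% to 8.2%, so target is being removed about as fast as it forms, and the reading gives T* = 0.111 M. Over that stretch of midnight the readings give starting material a first-order constant of 0.181 /min. In noon, with target near a third of T*, the constant reads 0.122 /min. If the constant grows in step with target, noon puts its value at zero target at 0.0935 /min, about half of the midnight value. So by these readings starting material divides about evenly at T*, the symmetric case: one share goes on to target and takes partner, the other removes target.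

The ceiling rule has a border, which a balance finds. Suppose that each forming of target takes one starting material and one partner, that each removal takes one starting material and one target, and that starting material is used up. Then partner used plus removals equals c, and partner used minus removals equals target, so partner used is half the sum of c and target. Dividing that by D, with target at T*, gives the partner demand Φ, and a value of one is the border. Amber's Φ is 1.09.

Midnight's Φ is 0.926, under the border. Red's Φ is 0.593, which by the balance leaves 40.8% of its partner once starting material is used up. Amber's Φ lies over the border, so by the balance partner is the limiting reagent in amber, and starting material still present when partner is used up goes on removing target. The reckoning here therefore commits to a row that climbs towards T* up to red and drops at amber.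

The forecast gives 0.066 M, 0.09 M, 0.106 M and 0.112 M, a row that “rises all the way towards the ceiling”, and so it parts from this reckoning at amber.

The flasks give 0.0698 M, 0.0958 M, 0.114 M and 0.0927 M: the row rises, then falls.

    starting material → intermediate (k = 0.0938 /min)
    partner + intermediate → target (k = 8.27 /M/min)
    2 intermediate → homo product (k = 5.40 /M/min)
    starting material + target → side product (k = 0.796 /M/min)

In teal at 20.0 min, the path through intermediate uses starting material at 1.7 times the rate of the path with target. T* over teal's target at that time is 1.59. Amber, with Φ at 1.09, has 4.14% of its partner left at 20.0 min. Red, reckoned to keep 40.8% of its partner, holds 41.0% of it at 200 min.

The earlier runs and the new flask are simulated with made-up constants; scatter was added.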